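**Retrosynthetic overview**
1. The target (GA55) is 1β-hydroxy-GA1, which is gibberellic acid (GA3) formally hydrated across C1=C2 with the new OH on C1β. GA3 supplies rings A–D, the 19,10-lactone and the centres C4, C5, C6, C8, C9, C10 and C13, so no ring is formed in the route.
2. C7 acid ⇐ allyl ester, removed last under neutral conditions.
3. C3β–OH ⇐ C3 ketone, by equatorial hydride delivery from a bulky borohydride.
4. C1β–OH ⇐ 1-en-3-one, by conjugate borylation and C–B oxidation.
5. Enone ⇐ allylic oxidation of GA3 allyl ester ⇐ GA3 + allyl bromide.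

Assumption: gibberellic acid (GA3), a bulk fermentation product stocked by the usual catalogue suppliers, is taken as a commercially available starting material.

**Route**

Step 1
Reactants: 1 gibberellic acid (GA3); 2 allyl bromide
Product: 3 GA3 allyl ester
Conditions: allyl bromide (1.5 equiv), KHCO3 (2 equiv), DMF, rt
Reagents that add atoms: allyl bromide, C=CCBr
Why: Carboxylate O-alkylation (SN2) in which KHCO3 ionises only the C7 acid, so the 3-OH stays protonated, the base-triggered lactone migration of GA3 cannot start, and no stereocentre is touched.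

Step 2
Reactants: 3 GA3 allyl ester
Product: 4 3-dehydro-GA3 allyl ester
Conditions: activated MnO2 (20 equiv), CH2Cl2, rt
Reagents that add atoms: none
Why: Allylic alcohol oxidation on MnO2, which takes only the secondary allylic 3-OH (the tertiary 13-OH cannot react) and deliberately erases C3 to turn C1 into a Michael acceptor.

Step 3
Reactants: 4 3-dehydro-GA3 allyl ester; 5 bis(pinacolato)diboron
Product: 7 3-dehydro-GA55 allyl ester, via 1β-pinacolboryl-3-ketone 6 (not isolated)
Conditions: B2pin2 (1.1 equiv), CuCl (5 mol%), DPEphos (5 mol%), NaOt-Bu (10 mol%), MeOH (2 equiv), THF, rt; then NaBO3·4H2O (5 equiv), THF/H2O, rt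
Reagents that add atoms: bis(pinacolato)diboron, CC1(C)OB(OC1(C)C)B1OC(C)(C)C(C)(C)O1 (boron held only in 6); sodium perborate tetrahydrate, [Na+].[O-]OB=O.O.O.O.O (the C1 oxygen of 7)
Why: Copper-catalysed conjugate borylation followed by stereoretentive C–B oxidation, in which the boryl group enters C1 axially from the open β face of ring A, anti to the axial C10–O bond of the lactone bridge that caps the α face, so the new centre is 1β-OH.

Step 4
Reactants: 7 3-dehydro-GA55 allyl ester
Product: 8 GA55 allyl ester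
Conditions: KBH(s-Bu)3 (2.5 equiv), THF, −78 °C; AcOH quench at −78 °C
Reagents that add atoms: none
Why: Reagent-controlled ketone reduction with a bulky trialkylborohydride, where axial β-face approach to C3 is blocked by the syn-axial 1β-oxygen and 5β-H, so hydride enters equatorially from the α side and gives the axial 3β-alcohol cis to the 1β-OH, while the ester and lactone are inert at −78 °C.

Step 5
Reactants: 8 GA55 allyl ester
Product: 9 GA55
Conditions: Pd(PPh3)4 (5 mol%), morpholine (5 equiv), THF, rt; then aqueous citric acid to pH 3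
Reagents that add atoms: none
Why: Tsuji–Trost deallylation, in which zerovalent palladium ionises the allyl ester to a π-allyl complex that morpholine traps, freeing the acid under neutral conditions that leave the lactone, the 1,3-diol, the 13-OH and the 16-ene alone and touch no stereocentre.

**Compound list**
1 | gibberellic acid (GA3; 3β,13-dihydroxy-1,16-diene-7-oic acid with 19,10α-lactone) | C=C1C[C@]23C[C@@]1(O)CC[C@H]2[C@@]12OC(=O)[C@@](C)([C@H]1[C@@H]3C(=O)O)[C@@H](O)C=C2 | starting material
2 | allyl bromide | C=CCBr | starting material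
3 | GA3 allyl ester (C7 allyl ester of 1) | C=C1C[C@]23C[C@@]1(O)CC[C@H]2[C@@]12OC(=O)[C@@](C)([C@H]1[C@@H]3C(=O)OCC=C)[C@@H](O)C=C2 | intermediate
4 | 3-dehydro-GA3 allyl ester (1-en-3-one) | C=C1C[C@]23C[C@@]1(O)CC[C@H]2[C@@]12OC(=O)[C@@](C)([C@H]1[C@@H]3C(=O)OCC=C)C(=O)C=C2 | intermediate
5 | bis(pinacolato)diboron | CC1(C)OB(OC1(C)C)B1OC(C)(C)C(C)(C)O1 | starting material
6 | 1β-pinacolboryl-3-ketone (3-dehydro-GA1 allyl ester with Bpin on C1β) | C=C1C[C@]23C[C@@]1(O)CC[C@H]2[C@@]12OC(=O)[C@@](C)([C@H]1[C@@H]3C(=O)OCC=C)C(=O)C[C@H]2B4OC(C)(C)C(C)(C)O4 | intermediate (not isolated)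
7 | 3-dehydro-GA55 allyl ester (1β,13-dihydroxy-3-ketone) | C=C1C[C@]23C[C@@]1(O)CC[C@H]2[C@@]12OC(=O)[C@@](C)([C@H]1[C@@H]3C(=O)OCC=C)C(=O)C[C@H]2O | intermediate
8 | GA55 allyl ester (1β,3β,13-triol) | C=C1C[C@]23C[C@@]1(O)CC[C@H]2[C@@]12OC(=O)[C@@](C)([C@H]1[C@@H]3C(=O)OCC=C)[C@@H](O)C[C@H]2O | intermediate
9 | GA55 (1β-hydroxy-GA1) | C=C1C[C@]23C[C@@]1(O)CC[C@H]2[C@@]12OC(=O)[C@@](C)([C@H]1[C@@H]3C(=O)O)[C@@H](O)C[C@H]2O | target

**Totals**
Total step count: 5. Longest linear sequence: 5 steps (1 → 3 → 4 → 7 → 8 → 9).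

**Steps most likely to fail, with fallbacks**

Step 3 (conjugate borylation and oxidation). The risks are cleavage of the base-sensitive β-keto lactone by alkoxide and incomplete face selectivity at C1. The fallback sets out from 4 and comes back at 7. Enone 4 is epoxidised under anhydrous Weitz–Scheffer conditions (t-BuOOH, DBU, CH2Cl2, 0 °C), hydroperoxide adding to C1 from the β face and closing to the 1β,2β-epoxy-3-ketone allyl ester F1. SmI2 (2.2 equiv, THF/MeOH, −90 °C) then cleaves only the C2–O bond next to the ketone, leaving the C1β–O bond, and gives 7.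

Step 4 (C3 reduction). The risk is formation of the 3α-epimer, or retro-aldol epimerisation of the C3 alkoxide if the mixture warms before the quench. The fallback sets out from 7 and comes back at 8, and swaps steric control for chelation control. Treatment of 7 with Et2BOMe (THF/MeOH 4:1, −78 °C) gives the 1-O-diethylboryl chelate F2, in which boron bridges the axial 1β-oxygen and the C3 carbonyl oxygen. NaBH4 at −78 °C then attacks the only open face, α (Narasaka–Prasad syn-1,3-diol reduction), and repeated evaporation from MeOH/AcOH strips boron to give 8.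

Step 5 (deallylation and isolation of the polar triol acid). The risk is loss or damage of the product during unmasking. The fallback sets out from 1 and comes back at 9 and uses no protecting group. It is held in reserve because copper catalysis on a free acid is less precedented and the acids are harder to purify. GA3 1 is oxidised directly with MnO2 (acetone, rt) to 3-dehydro-GA3 F3. Its sodium salt (1.05 equiv NaOt-Bu) is borylated as in step 3 (CuCl, DPEphos, B2pin2, MeOH, THF) to the 1β-pinacolboryl-3-oxo acid F4, which is oxidised in the same flask with NaBO3·4H2O and acidified to 3-dehydro-GA55 F5. KBH(s-Bu)3 (3.5 equiv, THF, −78 °C, AcOH quench) then reduces F5 to 9.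

**Further compounds**
F1 | step 3 | 1β,2β-epoxy-3-ketone allyl ester (1β,2β-epoxy-3-dehydro-GA1 allyl ester) | C=C1C[C@]23C[C@@]1(O)CC[C@H]2[C@@]12OC(=O)[C@@](C)([C@H]1[C@@H]3C(=O)OCC=C)C(=O)[C@H]4O[C@@H]24
F2 | step 4 | 1-O-diethylboryl chelate of 7 | C=C1C[C@]23C[C@@]1(O)CC[C@H]2[C@@]12OC(=O)[C@@](C)([C@H]1[C@@H]3C(=O)OCC=C)C(=O)C[C@H]2OB(CC)CC
F3 | step 5 | 3-dehydro-GA3 (free acid) | C=C1C[C@]23C[C@@]1(O)CC[C@H]2[C@@]12OC(=O)[C@@](C)([C@H]1[C@@H]3C(=O)O)C(=O)C=C2
F4 | step 5 | 1β-pinacolboryl-3-oxo acid (free-acid analogue of 6) | C=C1C[C@]23C[C@@]1(O)CC[C@H]2[C@@]12OC(=O)[C@@](C)([C@H]1[C@@H]3C(=O)O)C(=O)C[C@H]2B4OC(C)(C)C(C)(C)O4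
F5 | step 5 | 3-dehydro-GA55 (free acid) | C=C1C[C@]23C[C@@]1(O)CC[C@H]2[C@@]12OC(=O)[C@@](C)([C@H]1[C@@H]3C(=O)O)C(=O)C[C@H]2O
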